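The target is disconnected at two adjacent bonds of its single benzene ring: the C1–CH2 bond to the side chain and the C6–O bond. Because C1, C6 and C5 (OMe) are contiguous, they map onto an aryne spanning C1–C6 with the C5 methoxy group beside it. In one operation a chiral C,O-dimetalated 2-hydroxytridecyl nucleophile adds at C1, and the resulting C6 aryl-metal is borylated and oxidised to the phenol. The aryne precursor is the triisopropylsilyl ether of 3-fluoro-5-methoxyphenol (the silyloxy carbon becomes C3). The nucleophile comes from (R)-1-chlorotridecan-2-ol, made from (R)-epichlorohydrin, so the only stereocentre is bought and never touched.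

Key step: step 3

Remark: ring numbering throughout is C1 (side chain), C3 (free OH), C5 (OMe), C6 (OAc); the side-chain carbinol carbon is (R), and opening (R)-epichlorohydrin at its ring CH2 gives the (R)-chlorohydrin because CH2Cl still outranks the new alkyl chain.

Step 1
Reactants: 1 3-fluoro-5-methoxyphenol
Product: 2 (3-fluoro-5-methoxyphenoxy)triisopropylsilane
Conditions: TIPSCl, imidazole, DMF, rt
Reagents that add atoms: chlorotriisopropylsilane (TIPSCl), CC(C)[Si](Cl)(C(C)C)C(C)C
Why: Imidazole-promoted silylation of a phenol is routine, and the bulky triisopropylsilyl ether is chosen because it withstands sec-butyllithium and shields the two ring positions next to it in step 3.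

Step 2
Reactants: 3 (R)-epichlorohydrin; 4 1-bromodecane
Product: 6 (R)-1-chlorotridecan-2-ol, via decylmagnesium bromide 5 (not isolated)
Conditions: 4, Mg, THF, rt → 45 °C; then 3, CuI (10 mol %), THF, −40 °C; aq NH4Cl
Reagents that add atoms: none
Why: Copper-catalysed Grignard opening of a terminal epoxide takes place by SN2 attack at the unsubstituted ring CH2 and leaves the chloride intact at low temperature; the stereocentre is not a reaction site, so the (R) configuration of 3 is carried into 6.

Step 3
Reactants: 2 (3-fluoro-5-methoxyphenoxy)triisopropylsilane; 6 (R)-1-chlorotridecan-2-ol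
Product: 13 (R)-1-[2-hydroxy-3-methoxy-5-(triisopropylsilyloxy)phenyl]tridecan-2-ol, via dilithio alkoxide 7 (not isolated), via dimagnesio alkoxide 8 (not isolated), via aryllithium 9 (not isolated), via aryne 10 (not isolated), via arylmagnesium adduct 11 (not isolated), via arylboronate 12 (not isolated)
Conditions: 6 (1.5 equiv), n-BuLi, then LiDBB (2 equiv), THF, −78 °C; MgBr2·OEt2 (2 equiv per 6), −78 °C; separately 2, s-BuLi, THF, −78 °C; combine, −78 → −30 °C; B(OMe)3, −78 → 0 °C; AcOH, 30% H2O2, 0 °C → rt
Reagents that add atoms: hydrogen peroxide, OO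
Why: Proposed new method: s-BuLi removes the ring hydrogen between F and OMe of 2 (the most acidic site, the two other ring positions being shielded by the triisopropylsilyl ether) to give 9, which loses LiF on warming to aryne 10, while 6 is converted by O-deprotonation, reductive C–Cl lithiation with the arene radical anion (7) and Li-to-Mg exchange into 8, whose primary carbanion adds to the aryne carbon remote from OMe (C1); the C6 arylmagnesium 11 is then borylated to 12 and oxidised with retention by 1,2-aryl shift from boron to oxygen. The closest known reaction type is the three-component coupling of 3-methoxybenzynes, generated from ortho-lithiated 3-fluoroanisoles, with Grignard reagents and an electrophile, and beta-oxido organolithiums from chlorohydrins are known separately, but a beta-oxido carbanion has not been used as the aryne partner. No ring is closed and no stereocentre is formed, since C2 of the side chain comes from 6 and no bond to it is made or broken. Regioselectivity of the addition is set by the C5 methoxy group, whose inductive pull and distortion of the aryne direct the nucleophile to C1 and leave the charge at C6, where the methoxy oxygen and the side-chain alkoxide can chelate the metal. Chemoselectivity for carbon over oxygen attack follows from the far higher nucleophilicity of the C–Mg bond compared with the magnesium alkoxide, and beta-elimination to 1-tridecene is held back by the poor leaving-group ability of the oxide, by magnesium (used without excess, so that 9 is not turned into a sluggish fluoroaryl Grignard) and by not exceeding about −30 °C. LiDBB replaces lithium naphthalenide so that no arene prone to cycloaddition with the aryne is present.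

Step 4
Reactants: 13 (R)-1-[2-hydroxy-3-methoxy-5-(triisopropylsilyloxy)phenyl]tridecan-2-ol
Product: 14 (R)-1-[2-acetoxy-3-methoxy-5-(triisopropylsilyloxy)phenyl]tridecan-2-yl acetate
Conditions: Ac2O, pyridine, DMAP (cat.), CH2Cl2, 0 °C → rt
Reagents that add atoms: acetic anhydride, CC(=O)OC(C)=O
Why: DMAP-catalysed acylation (nucleophilic catalysis) esterifies both the hindered C6 phenol and the secondary alcohol, while the aryl silyl ether and the stereocentre are not affected.

Step 5
Reactants: 14 (R)-1-[2-acetoxy-3-methoxy-5-(triisopropylsilyloxy)phenyl]tridecan-2-yl acetate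
Product: 15 (R)-1-(2-acetoxy-5-hydroxy-3-methoxyphenyl)tridecan-2-yl acetate (target)
Conditions: TBAF, AcOH (1:1.2), THF, 0 °C → rt
Reagents that add atoms: none
Why: Fluoride-induced cleavage of the aryl silyl ether is driven by the Si–F bond, and the acetic acid buffer protonates the phenoxide as it forms so that neither acetate should be hydrolysed or transferred; the new C3 hydroxyl is para to the C6 acetate, which rules out intramolecular migration.

Compound list
1 | 3-fluoro-5-methoxyphenol | COc1cc(O)cc(F)c1 | starting material
2 | (3-fluoro-5-methoxyphenoxy)triisopropylsilane | COc1cc(F)cc(O[Si](C(C)C)(C(C)C)C(C)C)c1 | intermediate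
3 | (R)-epichlorohydrin, (R)-2-(chloromethyl)oxirane | ClC[C@H]1CO1 | starting material
4 | 1-bromodecane | CCCCCCCCCCBr | starting material
5 | decylmagnesium bromide | CCCCCCCCCC[Mg]Br | intermediate (not isolated)
6 | (R)-1-chlorotridecan-2-ol | CCCCCCCCCCC[C@H](CCl)O | intermediate
7 | lithium (S)-1-lithiotridecan-2-olate (same spatial arrangement as 6; the descriptor changes only because CH2Li ranks below the alkyl chain) | CCCCCCCCCCC[C@H](C[Li])O[Li] | intermediate (not isolated)
8 | bromomagnesium (R)-1-(bromomagnesio)tridecan-2-olate | CCCCCCCCCCC[C@H](C[Mg]Br)O[Mg]Br | intermediate (not isolated)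
9 | [2-fluoro-6-methoxy-4-(triisopropylsilyloxy)phenyl]lithium | [Li]c1c(F)cc(O[Si](C(C)C)(C(C)C)C(C)C)cc1OC | intermediate (not isolated)
10 | 3-methoxy-5-(triisopropylsilyloxy)benzyne (1,2-didehydro-3-methoxy-5-(triisopropylsilyloxy)benzene) | COC1=CC(O[Si](C(C)C)(C(C)C)C(C)C)=CC#C1 | intermediate (not isolated)
11 | bromomagnesium (R)-1-[2-(bromomagnesio)-3-methoxy-5-(triisopropylsilyloxy)phenyl]tridecan-2-olate | CCCCCCCCCCC[C@H](Cc1cc(O[Si](C(C)C)(C(C)C)C(C)C)cc(OC)c1[Mg]Br)O[Mg]Br | intermediate (not isolated)
12 | bromomagnesium (R)-1-[2-(dimethoxyboryl)-3-methoxy-5-(triisopropylsilyloxy)phenyl]tridecan-2-olate | CCCCCCCCCCC[C@H](Cc1cc(O[Si](C(C)C)(C(C)C)C(C)C)cc(OC)c1B(OC)OC)O[Mg]Br | intermediate (not isolated)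
13 | (R)-1-[2-hydroxy-3-methoxy-5-(triisopropylsilyloxy)phenyl]tridecan-2-ol | CCCCCCCCCCC[C@H](Cc1cc(O[Si](C(C)C)(C(C)C)C(C)C)cc(OC)c1O)O | intermediate
14 | (R)-1-[2-acetoxy-3-methoxy-5-(triisopropylsilyloxy)phenyl]tridecan-2-yl acetate | CCCCCCCCCCC[C@H](Cc1cc(O[Si](C(C)C)(C(C)C)C(C)C)cc(OC)c1OC(C)=O)OC(C)=O | intermediate
15 | (R)-1-(2-acetoxy-5-hydroxy-3-methoxyphenyl)tridecan-2-yl acetate | CCCCCCCCCCC[C@H](Cc1cc(O)cc(OC)c1OC(C)=O)OC(C)=O | target

Total step count: 5. Longest linear sequence: 4 steps (steps 1, 3, 4, 5 or steps 2, 3, 4, 5).

Steps most likely to fail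

Step 3 (proposed new method). The temperature at which 9 loses LiF may lie above the range in which the beta-oxido carbanion survives. In that case beta-elimination of the nucleophile, self-condensation of the lithiated fluoroarene with its own aryne, or attack through oxygen would take over. The fallback sets out from 6 and comes back at 13, using known chemistry in which the polarity of the C1–CH2 bond formation is inverted so that a C1 aryllithium opens an epoxide. Chlorohydrin 6 is closed with NaOH in aqueous THF to (R)-2-undecyloxirane F1. Commercial 5-bromovanillin (O=Cc1cc(Br)c(O)c(OC)c1) is benzylated (BnBr, K2CO3, DMF) to 4-(benzyloxy)-3-bromo-5-methoxybenzaldehyde F2. Its formyl group is exchanged for oxygen by Baeyer–Villiger oxidation with mCPBA, giving 4-(benzyloxy)-3-bromo-5-methoxyphenyl formate F3, and methanolysis (K2CO3, MeOH) gives 4-(benzyloxy)-3-bromo-5-methoxyphenol F4. Silylation (TIPSCl, imidazole) gives [4-(benzyloxy)-3-bromo-5-methoxyphenoxy]triisopropylsilane F5. Bromine–lithium exchange with n-BuLi in THF at −78 °C should give [2-(benzyloxy)-3-methoxy-5-(triisopropylsilyloxy)phenyl]lithium F6. This should open F1 at its CH2 terminus in the presence of BF3·OEt2 to give (R)-1-[2-(benzyloxy)-3-methoxy-5-(triisopropylsilyloxy)phenyl]tridecan-2-ol F7. Hydrogenolysis of the benzyl ether (H2, Pd/C, EtOAc) then returns to 13.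

Step 5. Partial loss of the aryl acetate, or its intermolecular transfer to the liberated phenoxide, may accompany the fluoride treatment. The fallback sets out from 14 and comes back at 15. The silyl ether is exchanged for a third acetate in one pot by fluoride-mediated desilylative acetylation (CsF, Ac2O, DMF, rt), giving (R)-1-(2,5-diacetoxy-3-methoxyphenyl)tridecan-2-yl acetate F8. The unhindered C3 aryl acetate, flanked by two ring hydrogens, is then removed by aminolysis with pyrrolidine (1 equiv, CH2Cl2, 0 °C). This should occur in preference to the doubly ortho-substituted C6 aryl acetate and the less electrophilic alkyl acetate, giving 15.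

Step 2. Bromide from the Grignard solution may open the epoxide in competition with the organocopper species, or the chloro-alkoxide may close to an epoxide on warming and be alkylated a second time. The fallback sets out from 3 and comes back at 6, and replaces the Grignard reagent by an acetylide. 1-Decyne is deprotonated with n-BuLi (THF, −78 °C) to dec-1-yn-1-yllithium F9. In the presence of BF3·OEt2 this should open 3 at the ring CH2 to give (R)-1-chlorotridec-4-yn-2-ol F10. Hydrogenation of the triple bond (H2, Pd/C, EtOAc) gives 6.

Further compounds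
F1 | step 3 | (R)-2-undecyloxirane | CCCCCCCCCCC[C@@H]1CO1
F2 | step 3 | 4-(benzyloxy)-3-bromo-5-methoxybenzaldehyde | O=Cc1cc(Br)c(OCc2ccccc2)c(OC)c1
F3 | step 3 | 4-(benzyloxy)-3-bromo-5-methoxyphenyl formate | O=COc1cc(Br)c(OCc2ccccc2)c(OC)c1
F4 | step 3 | 4-(benzyloxy)-3-bromo-5-methoxyphenol | Oc1cc(Br)c(OCc2ccccc2)c(OC)c1
F5 | step 3 | [4-(benzyloxy)-3-bromo-5-methoxyphenoxy]triisopropylsilane | CC(C)[Si](Oc1cc(Br)c(OCc2ccccc2)c(OC)c1)(C(C)C)C(C)C
F6 | step 3 | [2-(benzyloxy)-3-methoxy-5-(triisopropylsilyloxy)phenyl]lithium | [Li]c1cc(O[Si](C(C)C)(C(C)C)C(C)C)cc(OC)c1OCc1ccccc1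
F7 | step 3 | (R)-1-[2-(benzyloxy)-3-methoxy-5-(triisopropylsilyloxy)phenyl]tridecan-2-ol | CCCCCCCCCCC[C@H](Cc1cc(O[Si](C(C)C)(C(C)C)C(C)C)cc(OC)c1OCc1ccccc1)O
F8 | step 5 | (R)-1-(2,5-diacetoxy-3-methoxyphenyl)tridecan-2-yl acetate | CCCCCCCCCCC[C@H](Cc1cc(OC(C)=O)cc(OC)c1OC(C)=O)OC(C)=O
F9 | step 2 | dec-1-yn-1-yllithium | [Li]C#CCCCCCCCC
F10 | step 2 | (R)-1-chlorotridec-4-yn-2-ol | CCCCCCCCC#CC[C@H](CCl)O
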